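The data are calculated from invented constants, noise included.

We have to decide how much coupling partner to charge, so follow one molecule of it through the flask.

| setting | west | south-west | flask |
|---|---|---|---|
| starting material | 0.010 M | 0.010 M | 0.010 M |
| coupling partner | 0.0050 M | 0.0075 M | 0.0100 M |
| remark | run made earlier | run made earlier |  |
| time |  |  | 1.5 h |

| run | time / min | first product / % |
|---|---|---|
| west | 10.0 | 41.7 |
| west | 20.0 | 47.7 |
| west | 30.0 | 49.7 |
| west | 40.0 | 48.9 |
| west | 50.0 | 49.6 |
| south-west | 4.00 | 40.3 |
| south-west | 8.00 | 55.3 |
| south-west | 15.0 | 64.9 |
| south-west | 30.0 | 71.3 |
| south-west | 50.0 | 72.8 |

(each reading ± 1 percentage point)

- first product is meant together with its crystals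
- solid, in amounts per volume of the solution: crystals
- the numbers in the tables scatter by 1 percentage point (one standard deviation)
- candidate steps: coupling partner <-> dormant form; starting material + coupling partner -> first product; coupling partner + first product -> double product; crystals <-> first product; coupling partner + double product -> triple product

- equivalents of coupling partner to starting material, everything else as given, that leave most first product at 1.5 h
- the amount of first product then, in percent of the starting material charged
- the amount of first product with the amounts as given

*Where can a molecule of coupling partner go?* It can meet starting material, which gives first product, or meet first product, which gives double product and so uses up first product. It can also rest as dormant form, or meet double product, which gives triple product.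

*What do the runs say about its chances?* Coupling partner is the limiting reagent in both runs, so I take its charge as spent at the plateau. In the south-west run, 72.8 % of first product stands against a charge of 75.0 %, which gives 0.971. That is the landing share, first product made per coupling partner spent. The west run reads 0.992, and each reading carries a scatter of 1 percentage point.

*And at one equivalent?* My own reckoning gives a ceiling of 97.1 % once the charge is spent.

*But is it spent by 1.5 h?* That is the weak spot. The south-west run still moved from 71.3 % to 72.8 % after 30.0 min, and here both reagents thin together. So I commit to something below that ceiling, without a figure.

The forecast does give figures: 90 % (86 % to 94 %) as charged, and 92 % at 1.1 equiv. Its grounds: “The plateaus sit close to the charge”.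

The flask gives 94.5 % as charged, and 98.1 % at 1.19 equiv, which is 6.1 points above the forecast's best.

    coupling partner ⇌ dormant form (K = 0.300, k = 0.0122 /s)
    starting material + coupling partner → first product (k = 0.571 /M/s)
    coupling partner + first product → double product (k = 0.0206 /M/s)
    crystals ⇌ first product, rate k4*(cs4 - [first product]) while solid is left; crystals form when [first product] > cs4 (solubility = 0.770 mM, k = 1.68 /s)
    coupling partner + double product → triple product (k = 0.534 /M/s)

In the flask at 1.50 h, 2.5 % of the coupling partner's charge is free and 0.757 % is dormant, so 96.7 % is spent. Times the landing share, that makes 93.9 % of first product, against 94.5 % found. The neighbouring flask is the same flask charged with 0.0025 M of coupling partner, which is 25.0 % of the starting material. The landing share promises 24.3 % of first product there. In that neighbouring flask at 1.50 h, free coupling partner stands at 0 %, dormant form at 1.10 × 10⁻¹¹ M, and first product at 24.9 %.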